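**Retrosynthetic overview**

1. Ring B (butenolide) is disconnected last-formed-first: O-acylation/intramolecular Wittig leads back to an (R)-α-hydroxy ketone and Ph3P=C=C=O. Ring A (trimethylcyclohexene) is never made; it comes with dihydro-β-ionone.
2. Key disconnection: the bond between the homoallylic CH2 of the C16 chain and the olefin carbon that bears CH2OH. Forward, a copper-catalysed anti-carbomagnesiation of a 2-alkyn-1-ol by the homoallyl Grignard reagent joins the C16 and C9 halves and creates the E trisubstituted allylic alcohol in the same operation.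
3. Enabling feature: the oxygen of the primary CH2OH group on that carbon. As magnesium alkoxide it ties Mg to the distal alkyne carbon in a five-membered O–CH2–C=C–Mg ring, which dictates regiochemistry and anti addition. The future ring B travels as a Grignard-inert 1,3-dioxan-5-one RAMP hydrazone.
4. C16 half: methyl ketone → terminal alkyne → Zr-catalysed carboalumination/ethylene oxide (E olefin) → bromide. C9 half: RAMP-hydrazone alkylation of 2,2-dimethyl-1,3-dioxan-5-one with a 4-silyloxybut-2-ynyl bromide sets the only stereocentre.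
5. Ring order: ring A present from the start; the auxiliary dioxane ring is present from step 6 to step 10; ring B is closed in step 12.

Key step: step 9

Remark: the configuration is read from the SMILES (butenolide C-5 = R, both chain olefins E); RAMP is chosen because azaenolate alkylation in the RAMP series is expected to give the 4R dioxanone centre that maps onto C-5 (SAMP would serve if the sense proved opposite).

**Route**

Step 1
Reactants: 1 dihydro-β-ionone
Product: 3 2-(but-3-yn-1-yl)-1,3,3-trimethylcyclohex-1-ene, via enol phosphate 2 (not isolated)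
Conditions: LiN(i-Pr)2 (1.05 equiv), THF, −78 °C; ClP(O)(OEt)2, −78 °C → rt; LiN(i-Pr)2 (2.3 equiv), −78 °C → rt; dil. HCl
Reagents that add atoms: none
Why: Kinetic deprotonation at the methyl group, O-phosphorylation and base-induced loss of diethyl phosphate (methyl ketone to terminal alkyne by enol phosphate elimination) should give the alkyne, the tetrasubstituted ring olefin being inert to amide base.

Step 2
Reactants: 3 2-(but-3-yn-1-yl)-1,3,3-trimethylcyclohex-1-ene
Product: 6 (3E)-4-methyl-6-(2,6,6-trimethylcyclohex-1-en-1-yl)hex-3-en-1-ol, via vinylalane 4 (not isolated), via lithium alanate 5 (not isolated)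
Conditions: Me3Al (2 equiv), Cp2ZrCl2 (0.25 equiv), ClCH2CH2Cl, rt; volatiles removed, hexane; n-BuLi, −78 → 0 °C; ethylene oxide, THF, 0 °C → rt; dil. HCl
Reagents that add atoms: trimethylaluminium C[Al](C)C; ethylene oxide C1CO1
Why: Zirconium-catalysed syn-carboalumination of the terminal alkyne (Negishi carboalumination) places methyl and aluminium cis with the metal on the terminal carbon, and the derived alkenyl alanate opens ethylene oxide with retention, so the E olefin and the two-carbon alcohol arm should form in one flask.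

Step 3
Reactants: 6 (3E)-4-methyl-6-(2,6,6-trimethylcyclohex-1-en-1-yl)hex-3-en-1-ol
Product: 7 2-[(3E)-6-bromo-3-methylhex-3-en-1-yl]-1,3,3-trimethylcyclohex-1-ene
Conditions: CBr4, PPh3, CH2Cl2, 0 °C
Reagents that add atoms: carbon tetrabromide BrC(Br)(Br)Br
Why: Appel bromination of a primary alcohol runs under neutral conditions that should leave the tri- and tetrasubstituted olefins untouched.

Step 4
Reactants: 8 but-2-yne-1,4-diol
Product: 9 4-[(tert-butyldimethylsilyl)oxy]but-2-yn-1-ol
Conditions: 8 (4 equiv), TBSCl (1 equiv), imidazole, DMF, 0 °C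
Reagents that add atoms: tert-butyldimethylsilyl chloride CC(C)(C)[Si](C)(C)Cl
Why: Silyl ether formation on a symmetrical diol used in excess should give mainly the mono-ether, the surplus diol being removed by aqueous wash.

Step 5
Reactants: 9 4-[(tert-butyldimethylsilyl)oxy]but-2-yn-1-ol
Product: 10 [(4-bromobut-2-yn-1-yl)oxy](tert-butyl)dimethylsilane
Conditions: CBr4, PPh3, CH2Cl2, 0 °C
Reagents that add atoms: carbon tetrabromide BrC(Br)(Br)Br
Why: Appel bromination converts the propargylic alcohol into the bromide without acid, so the silyl ether should survive.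

Step 6
Reactants: 11 2,2-dimethyl-1,3-dioxan-5-one; 12 RAMP, (2R)-1-amino-2-(methoxymethyl)pyrrolidine
Product: 13 (2R)-N-(2,2-dimethyl-1,3-dioxan-5-ylidene)-2-(methoxymethyl)pyrrolidin-1-amine
Conditions: benzene, reflux, Dean–Stark trap
Reagents that add atoms: none
Why: Hydrazone formation by condensation of the ketone with the 1,1-disubstituted hydrazine attaches the auxiliary and masks the carbonyl group for all steps up to step 10.

Step 7
Reactants: 13 (2R)-N-(2,2-dimethyl-1,3-dioxan-5-ylidene)-2-(methoxymethyl)pyrrolidin-1-amine; 10 [(4-bromobut-2-yn-1-yl)oxy](tert-butyl)dimethylsilane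
Product: 15 (2R)-N-[(4R)-4-{4-[(tert-butyldimethylsilyl)oxy]but-2-yn-1-yl}-2,2-dimethyl-1,3-dioxan-5-ylidene]-2-(methoxymethyl)pyrrolidin-1-amine, via lithium azaenolate 14 (not isolated)
Conditions: t-BuLi (1.05 equiv), THF, −78 °C; then 10, −100 °C → rt
Reagents that add atoms: none
Why: Enders RAMP-hydrazone alkylation, in which the methoxy-chelated lithium azaenolate is attacked by the propargylic bromide (SN2) on the face anti to the pyrrolidine substituent, should set the 4R centre, the only stereocentre of the target.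

Step 8
Reactants: 15 (2R)-N-[(4R)-4-{4-[(tert-butyldimethylsilyl)oxy]but-2-yn-1-yl}-2,2-dimethyl-1,3-dioxan-5-ylidene]-2-(methoxymethyl)pyrrolidin-1-amine
Product: 16 4-[(4R)-2,2-dimethyl-5-{[(2R)-2-(methoxymethyl)pyrrolidin-1-yl]imino}-1,3-dioxan-4-yl]but-2-yn-1-ol
Conditions: Bu4NF, THF, 0 °C
Reagents that add atoms: none
Why: Fluoride-induced desilylation frees the propargylic hydroxyl while the acid-labile hydrazone and acetonide, both stable to fluoride, should remain.

Step 9
Reactants: 7 2-[(3E)-6-bromo-3-methylhex-3-en-1-yl]-1,3,3-trimethylcyclohex-1-ene; 16 4-[(4R)-2,2-dimethyl-5-{[(2R)-2-(methoxymethyl)pyrrolidin-1-yl]imino}-1,3-dioxan-4-yl]but-2-yn-1-ol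
Product: 20 (2E,5E)-2-{2-[(4R)-2,2-dimethyl-5-{[(2R)-2-(methoxymethyl)pyrrolidin-1-yl]imino}-1,3-dioxan-4-yl]ethylidene}-6-methyl-8-(2,6,6-trimethylcyclohex-1-en-1-yl)oct-5-en-1-ol, via Grignard reagent 17 (not isolated), via bromomagnesium alkoxide 18 (not isolated), via oxamagnesacycle 19 (not isolated)
Conditions: 7 (2 equiv), Mg, THF, 40 °C; separately 16, MeMgBr (1.0 equiv), THF, 0 °C; combined, CuI (10 mol%), THF, −10 °C → rt; aq. NH4Cl
Reagents that add atoms: none
Why: The alkylcopper/magnesium species formed from 17 and catalytic CuI is bound by the magnesium alkoxide 18 and delivers the alkyl group to the alkyne carbon next to the CH2O group while magnesium ends on the distal carbon on the opposite face, held in the five-membered oxamagnesacycle 19, whose protonation gives 20. The closest known reaction type is the copper-catalysed anti-carbomagnesiation of 2-alkyn-1-ols with alkyl Grignard reagents, the standard entry to 2-alkylallylic alcohols and, with iodine quench, to (Z)-3-iodo-2-alkylallylic alcohols. No ring of the target is closed here; the only ring formed is the transient O–C–C=C–Mg chelate, closed by coordination of the alkoxide oxygen to magnesium. No stereocentre is created; the new stereo element is the E olefin, controlled by the anti addition that the chelate enforces (CH2OH cis to H, C16 chain cis to the CH2 that leads to the dioxane). The step needs regioselectivity (alkyl to the proximal alkyne carbon), anti stereoselectivity and chemoselectivity, secured in turn by the free hydroxyl, by the chelate, and by the absence of a leaving group on the other propargylic carbon (no allene formation) together with the inertness of the N,N-dialkylhydrazone and the acetonide to Grignard reagents. One operation thus joins the C16 and C9 halves and turns a geometry-free alkyne into the trisubstituted allylic alcohol of the target.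

Step 10
Reactants: 20 (2E,5E)-2-{2-[(4R)-2,2-dimethyl-5-{[(2R)-2-(methoxymethyl)pyrrolidin-1-yl]imino}-1,3-dioxan-4-yl]ethylidene}-6-methyl-8-(2,6,6-trimethylcyclohex-1-en-1-yl)oct-5-en-1-ol
Product: 22 (3R,5E,9E)-1,3-dihydroxy-6-(hydroxymethyl)-10-methyl-12-(2,6,6-trimethylcyclohex-1-en-1-yl)dodeca-5,9-dien-2-one, via dioxanone 21 (not isolated)
Conditions: sat. aq. (CO2H)2, Et2O, rt; then Dowex 50WX8 (H+ form), THF/H2O, rt
Reagents that add atoms: water O
Why: Two-phase oxalic acid hydrolysis is the mild cleavage used for RAMP hydrazones of dioxanones and should not racemise the α-centre, and acetal hydrolysis on the acidic resin then removes the acetonide under conditions the allylic alcohol and the olefins should tolerate.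

Step 11
Reactants: 22 (3R,5E,9E)-1,3-dihydroxy-6-(hydroxymethyl)-10-methyl-12-(2,6,6-trimethylcyclohex-1-en-1-yl)dodeca-5,9-dien-2-one
Product: 23 (3R,5E,9E)-1-[(tert-butyldimethylsilyl)oxy]-6-{[(tert-butyldimethylsilyl)oxy]methyl}-3-hydroxy-10-methyl-12-(2,6,6-trimethylcyclohex-1-en-1-yl)dodeca-5,9-dien-2-one
Conditions: TBSCl (2.1 equiv), imidazole, CH2Cl2, −20 → 0 °C
Reagents that add atoms: tert-butyldimethylsilyl chloride CC(C)(C)[Si](C)(C)Cl
Why: Silyl ether formation is much faster at the two primary hydroxyls than at the hindered secondary ketol hydroxyl (steric discrimination), which must stay free for the lactonisation.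

Step 12
Reactants: 23 (3R,5E,9E)-1-[(tert-butyldimethylsilyl)oxy]-6-{[(tert-butyldimethylsilyl)oxy]methyl}-3-hydroxy-10-methyl-12-(2,6,6-trimethylcyclohex-1-en-1-yl)dodeca-5,9-dien-2-one
Product: 25 (5R)-4-{[(tert-butyldimethylsilyl)oxy]methyl}-5-[(2E,6E)-3-{[(tert-butyldimethylsilyl)oxy]methyl}-7-methyl-9-(2,6,6-trimethylcyclohex-1-en-1-yl)nona-2,6-dien-1-yl]furan-2(5H)-one, via acyloxy phosphorane 24 (not isolated)
Conditions: Ph3P=C=C=O (1.2 equiv), toluene, 90 °C
Reagents that add atoms: (triphenylphosphoranylidene)ketene O=C=C=P(c1ccccc1)(c1ccccc1)c1ccccc1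
Why: Addition of the secondary hydroxyl to the ketene ylide gives a stabilised acyloxy phosphorane that closes onto the neighbouring ketone (intramolecular Wittig reaction, Bestmann butenolide synthesis) under neutral conditions, so ring B should form without base that could epimerise C-5.

Step 13
Reactants: 25 (5R)-4-{[(tert-butyldimethylsilyl)oxy]methyl}-5-[(2E,6E)-3-{[(tert-butyldimethylsilyl)oxy]methyl}-7-methyl-9-(2,6,6-trimethylcyclohex-1-en-1-yl)nona-2,6-dien-1-yl]furan-2(5H)-one
Product: 26 (6E)-neomanoalide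
Conditions: HF·pyridine, pyridine/THF, 0 °C → rt
Reagents that add atoms: none
Why: Fluoride desilylation of both primary silyl ethers under buffered, slightly acidic conditions should avoid base-induced epimerisation at the γ-position and opening of the butenolide.

**Compound list**

1 | dihydro-β-ionone, 4-(2,6,6-trimethylcyclohex-1-en-1-yl)butan-2-one | CC1=C(CCC(C)=O)C(C)(C)CCC1 | starting material
2 | diethyl 4-(2,6,6-trimethylcyclohex-1-en-1-yl)but-1-en-2-yl phosphate (enol phosphate, not isolated) | CC1=C(CCC(=C)OP(=O)(OCC)OCC)C(C)(C)CCC1 | intermediate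
3 | 2-(but-3-yn-1-yl)-1,3,3-trimethylcyclohex-1-ene | CC1=C(CCC#C)C(C)(C)CCC1 | intermediate
4 | dimethyl[(1E)-2-methyl-4-(2,6,6-trimethylcyclohex-1-en-1-yl)but-1-en-1-yl]alane (vinylalane, not isolated) | CC1=C(CC/C(C)=C/[Al](C)C)C(C)(C)CCC1 | intermediate
5 | lithium butyl(dimethyl)[(1E)-2-methyl-4-(2,6,6-trimethylcyclohex-1-en-1-yl)but-1-en-1-yl]alanate (not isolated) | CC1=C(CC/C(C)=C/[Al-](C)(C)CCCC)C(C)(C)CCC1.[Li+] | intermediate
6 | (3E)-4-methyl-6-(2,6,6-trimethylcyclohex-1-en-1-yl)hex-3-en-1-ol | CC1=C(CC/C(C)=C/CCO)C(C)(C)CCC1 | intermediate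
7 | 2-[(3E)-6-bromo-3-methylhex-3-en-1-yl]-1,3,3-trimethylcyclohex-1-ene | CC1=C(CC/C(C)=C/CCBr)C(C)(C)CCC1 | intermediate
8 | but-2-yne-1,4-diol | OCC#CCO | starting material
9 | 4-[(tert-butyldimethylsilyl)oxy]but-2-yn-1-ol | CC(C)(C)[Si](C)(C)OCC#CCO | intermediate
10 | [(4-bromobut-2-yn-1-yl)oxy](tert-butyl)dimethylsilane | CC(C)(C)[Si](C)(C)OCC#CCBr | intermediate
11 | 2,2-dimethyl-1,3-dioxan-5-one | CC1(C)OCC(=O)CO1 | starting material
12 | RAMP, (2R)-1-amino-2-(methoxymethyl)pyrrolidine | COC[C@H]1CCCN1N | starting material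
13 | (2R)-N-(2,2-dimethyl-1,3-dioxan-5-ylidene)-2-(methoxymethyl)pyrrolidin-1-amine | COC[C@H]1CCCN1N=C1COC(C)(C)OC1 | intermediate
14 | lithium (2,2-dimethyl-4H-1,3-dioxin-5-yl)[(2R)-2-(methoxymethyl)pyrrolidin-1-yl]azanide (azaenolate, not isolated) | COC[C@H]1CCCN1N([Li])C1=COC(C)(C)OC1 | intermediate
15 | (2R)-N-[(4R)-4-{4-[(tert-butyldimethylsilyl)oxy]but-2-yn-1-yl}-2,2-dimethyl-1,3-dioxan-5-ylidene]-2-(methoxymethyl)pyrrolidin-1-amine | COC[C@H]1CCCN1N=C1COC(C)(C)O[C@@H]1CC#CCO[Si](C)(C)C(C)(C)C | intermediate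
16 | 4-[(4R)-2,2-dimethyl-5-{[(2R)-2-(methoxymethyl)pyrrolidin-1-yl]imino}-1,3-dioxan-4-yl]but-2-yn-1-ol | COC[C@H]1CCCN1N=C1COC(C)(C)O[C@@H]1CC#CCO | intermediate
17 | bromo[(3E)-4-methyl-6-(2,6,6-trimethylcyclohex-1-en-1-yl)hex-3-en-1-yl]magnesium (Grignard reagent, not isolated) | CC1=C(CC/C(C)=C/CC[Mg]Br)C(C)(C)CCC1 | intermediate
18 | bromomagnesium alkoxide of 16 (not isolated) | COC[C@H]1CCCN1N=C1COC(C)(C)O[C@@H]1CC#CCO[Mg]Br | intermediate
19 | 2,5-dihydro-1,2-oxamagnesole chelate with the (4R)-dioxanylmethyl group on C3 and the C16 chain on C4 (not isolated) | CC1=C(CC/C(C)=C/CCC2=C(C[C@H]3OC(C)(C)OCC3=NN3CCC[C@@H]3COC)[Mg]OC2)C(C)(C)CCC1 | intermediate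
20 | (2E,5E)-2-{2-[(4R)-2,2-dimethyl-5-{[(2R)-2-(methoxymethyl)pyrrolidin-1-yl]imino}-1,3-dioxan-4-yl]ethylidene}-6-methyl-8-(2,6,6-trimethylcyclohex-1-en-1-yl)oct-5-en-1-ol | CC1=C(CC/C(C)=C/CC/C(=C\C[C@H]2OC(C)(C)OCC2=NN2CCC[C@@H]2COC)CO)C(C)(C)CCC1 | intermediate
21 | (4R)-4-[(2E,6E)-3-(hydroxymethyl)-7-methyl-9-(2,6,6-trimethylcyclohex-1-en-1-yl)nona-2,6-dien-1-yl]-2,2-dimethyl-1,3-dioxan-5-one (not isolated) | CC1=C(CC/C(C)=C/CC/C(=C\C[C@H]2OC(C)(C)OCC2=O)CO)C(C)(C)CCC1 | intermediate
22 | (3R,5E,9E)-1,3-dihydroxy-6-(hydroxymethyl)-10-methyl-12-(2,6,6-trimethylcyclohex-1-en-1-yl)dodeca-5,9-dien-2-one | CC1=C(CC/C(C)=C/CC/C(=C\C[C@@H](O)C(=O)CO)CO)C(C)(C)CCC1 | intermediate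
23 | (3R,5E,9E)-1-[(tert-butyldimethylsilyl)oxy]-6-{[(tert-butyldimethylsilyl)oxy]methyl}-3-hydroxy-10-methyl-12-(2,6,6-trimethylcyclohex-1-en-1-yl)dodeca-5,9-dien-2-one | CC1=C(CC/C(C)=C/CC/C(=C\C[C@@H](O)C(=O)CO[Si](C)(C)C(C)(C)C)CO[Si](C)(C)C(C)(C)C)C(C)(C)CCC1 | intermediate
24 | (triphenylphosphoranylidene)acetate ester of 23 at the secondary hydroxyl (acyloxy phosphorane, not isolated) | CC1=C(CC/C(C)=C/CC/C(=C\C[C@@H](OC(=O)C=P(c2ccccc2)(c2ccccc2)c2ccccc2)C(=O)CO[Si](C)(C)C(C)(C)C)CO[Si](C)(C)C(C)(C)C)C(C)(C)CCC1 | intermediate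
25 | (5R)-4-{[(tert-butyldimethylsilyl)oxy]methyl}-5-[(2E,6E)-3-{[(tert-butyldimethylsilyl)oxy]methyl}-7-methyl-9-(2,6,6-trimethylcyclohex-1-en-1-yl)nona-2,6-dien-1-yl]furan-2(5H)-one | CC1=C(CC/C(C)=C/CC/C(=C\C[C@H]2OC(=O)C=C2CO[Si](C)(C)C(C)(C)C)CO[Si](C)(C)C(C)(C)C)C(C)(C)CCC1 | intermediate
26 | (6E)-neomanoalide, (5R)-4-(hydroxymethyl)-5-[(2E,6E)-3-(hydroxymethyl)-7-methyl-9-(2,6,6-trimethylcyclohex-1-en-1-yl)nona-2,6-dien-1-yl]furan-2(5H)-one | CC1=C(CC/C(C)=C/CC/C(=C\C[C@H]2OC(=O)C=C2CO)CO)C(C)(C)CCC1 | target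

**Step count and risks**

Total step count: 13. Longest linear sequence: 9 steps (steps 4, 5, 7, 8, 9, 10, 11, 12, 13 from but-2-yne-1,4-diol).

Steps most likely to fail:

Step 9 (key step). Transfer of a primary alkyl group with β-hydrogens to an internal alkyne may be slow, so that the copper derivative of 17 decomposes or copper is sequestered by the hydrazone nitrogens before carbometalation is complete. The fallback sets out from 16 and 7 and comes back at 20. Hydroxyl-directed trans-hydrostannation of 16 (Bu3SnH, catalytic [Cp*RuCl]4, CH2Cl2) should give (2Z)-4-[(4R)-2,2-dimethyl-5-{[(2R)-2-(methoxymethyl)pyrrolidin-1-yl]imino}-1,3-dioxan-4-yl]-2-(tributylstannyl)but-2-en-1-ol F1, with tin on the carbon next to CH2OH and anti to the new hydrogen. Iododestannylation (I2, CH2Cl2, 0 °C) should give the (Z)-2-iodoallylic alcohol F2 with retention. Zinc insertion into 7 (Zn dust, LiCl, THF) gives the alkylzinc bromide F3, and a Negishi coupling of F2 with F3 (Pd(OAc)2, SPhos, THF, rt; zerovalent palladium as active catalyst) forms the same bond with retention of olefin geometry and gives 20.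

Step 12. The intramolecular Wittig closure may be slow at a ketone flanked by the silyloxymethyl group, so that the acyloxy phosphorane decomposes or the ketol isomerises on prolonged heating. The fallback sets out from 23 and comes back at 25. Esterification of the secondary hydroxyl with diethylphosphonoacetic acid (N,N′-diisopropylcarbodiimide, DMAP, CH2Cl2) gives the phosphonoacetate F4, and an intramolecular Horner–Wadsworth–Emmons reaction under Masamune–Roush conditions (LiCl, i-Pr2NEt, MeCN, 0 °C) closes ring B to 25.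

Step 11. Silylation may spread to the secondary hydroxyl, or a silyl group may migrate from the primary to the secondary ketol oxygen. The fallback sets out from 22 and comes back at 26. A lipase (immobilised Candida antarctica lipase B) with vinyl acetate in t-BuOMe should acetylate only the two primary hydroxyls and give the diacetate F5. Ph3P=C=C=O in toluene at 90 °C then gives, through the acyloxy phosphorane F6, the butenolide diacetate F7. The same lipase in pH 7 phosphate buffer/acetone hydrolyses both primary acetates without touching the lactone and gives 26 directly.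

Further compounds
F1 | step 9 | (2Z)-4-[(4R)-2,2-dimethyl-5-{[(2R)-2-(methoxymethyl)pyrrolidin-1-yl]imino}-1,3-dioxan-4-yl]-2-(tributylstannyl)but-2-en-1-ol | CCCC[Sn](CCCC)(CCCC)/C(=C\C[C@H]1OC(C)(C)OCC1=NN1CCC[C@@H]1COC)CO
F2 | step 9 | (2Z)-4-[(4R)-2,2-dimethyl-5-{[(2R)-2-(methoxymethyl)pyrrolidin-1-yl]imino}-1,3-dioxan-4-yl]-2-iodobut-2-en-1-ol | I/C(=C\C[C@H]1OC(C)(C)OCC1=NN1CCC[C@@H]1COC)CO
F3 | step 9 | bromo[(3E)-4-methyl-6-(2,6,6-trimethylcyclohex-1-en-1-yl)hex-3-en-1-yl]zinc | CC1=C(CC/C(C)=C/CC[Zn]Br)C(C)(C)CCC1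
F4 | step 12 | (diethoxyphosphoryl)acetate ester of 23 at the secondary hydroxyl | CC1=C(CC/C(C)=C/CC/C(=C\C[C@@H](OC(=O)CP(=O)(OCC)OCC)C(=O)CO[Si](C)(C)C(C)(C)C)CO[Si](C)(C)C(C)(C)C)C(C)(C)CCC1
F5 | step 11 | diacetate of 22 at both primary hydroxyls (secondary hydroxyl free) | CC1=C(CC/C(C)=C/CC/C(=C\C[C@@H](O)C(=O)COC(C)=O)COC(C)=O)C(C)(C)CCC1
F6 | step 11 | (triphenylphosphoranylidene)acetate ester of F5 at the secondary hydroxyl | CC1=C(CC/C(C)=C/CC/C(=C\C[C@@H](OC(=O)C=P(c2ccccc2)(c2ccccc2)c2ccccc2)C(=O)COC(C)=O)COC(C)=O)C(C)(C)CCC1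
F7 | step 11 | (6E)-neomanoalide diacetate | CC1=C(CC/C(C)=C/CC/C(=C\C[C@H]2OC(=O)C=C2COC(C)=O)COC(C)=O)C(C)(C)CCC1
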